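**Retrosynthetic overview**
1. The target is the closed (lactol) tautomer of a 2-formylbenzoic acid. It is released last by acidic Si–O cleavage of a bis-silyl precursor in which the hemiacetal is locked as a silyl acetal.
2. The benzylic ester C–O bond comes from SN2 alkylation of rhizonic acid (2-hydroxy-4-methoxy-3,6-dimethylbenzoic acid) by a benzylic bromide, itself made by Wohl–Ziegler bromination of the aryl methyl group.
3. The only stereocentre is set by an isothiourea-catalysed silylative dynamic kinetic resolution of the racemic, ring–chain-equilibrating hydroxyphthalide (metal-free, new step).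
4. The hydroxyphthalide comes from carboxylate-directed ortho-lithiation/formylation of 2,4-dimethoxy-3-methylbenzoic acid, then BCl3 demethylation next to the lactone carbonyl. Rhizonic acid comes from atraric acid by 4-O-methylation and saponification.
5. Ring order: both benzene rings are bought; the γ-lactone (lactol) ring is the only ring formed, in step 3.

Assumption: the free hemiacetal racemises by ring–chain tautomerism in base, so it is carried as a silyl acetal and freed only in the last, acidic, cold step; the catalyst BTM is used as whichever antipode gives the (S)-silyl acetal.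

Phthalide numbering is used throughout (C1 lactone carbonyl, C3 acetal carbon). The descriptor (S) in the silyl acetals and (R) in 13 describe the same spatial arrangement, because OSi outranks the ring oxygen whereas OH does not.

**Route**

Step 1
Reactants: 1 atraric acid (methyl 2,4-dihydroxy-3,6-dimethylbenzoate)
Product: 2 methyl rhizonate (methyl 2-hydroxy-4-methoxy-3,6-dimethylbenzoate)
Conditions: MeI (1.1 equiv), K2CO3, acetone, reflux
Reagents that add atoms: iodomethane, CI
Why: Williamson O-methylation; the 2-OH is hydrogen-bonded to the ester carbonyl and flanked on both sides, so one equivalent of MeI alkylates only the free 4-OH.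

Step 2
Reactants: 2 methyl rhizonate
Product: 3 rhizonic acid (2-hydroxy-4-methoxy-3,6-dimethylbenzoic acid)
Conditions: KOH, DMSO/H2O, 90 °C; then cold 1 M HCl
Reagents that add atoms: potassium hydroxide (hydroxide oxygen), [OH-].[K+]
Why: Saponification of the hindered salicylate needs hot KOH in aqueous DMSO; the aryl methyl ether is inert and cold acidification avoids decarboxylation.

Step 3
Reactants: 4 2,4-dimethoxy-3-methylbenzoic acid
Product: 7 rac-3-hydroxy-5,7-dimethoxy-6-methylisobenzofuran-1(3H)-one, via dilithio benzoate 5 (not isolated), via formyl acid 6 (not isolated)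
Conditions: s-BuLi/TMEDA (2.2 equiv), THF, −78 °C; DMF; 2 M HCl, rt
Reagents that add atoms: N,N-dimethylformamide, CN(C)C=O
Why: Carboxylate-directed ortho-lithiation removes H-6, the only proton ortho to the lithium carboxylate (C2 and C3 are substituted); DMF formylation and acidification give the 2-formylbenzoic acid, which closes spontaneously to the racemic lactol.

Step 4
Reactants: 7 rac-3-hydroxy-5,7-dimethoxy-6-methylisobenzofuran-1(3H)-one
Product: 8 rac-3,7-dihydroxy-5-methoxy-6-methylisobenzofuran-1(3H)-one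
Conditions: BCl3 (2.5 equiv), CH2Cl2, −78 → 0 °C; then H2O
Reagents that add atoms: none
Why: Chelation-controlled Lewis-acid ether cleavage; BCl3 bridges the lactone carbonyl and the adjacent 7-OMe, so only that ether is cleaved, 5-OMe stays, and the lactol is restored on aqueous work-up.

Step 5
Reactants: 8 rac-3,7-dihydroxy-5-methoxy-6-methylisobenzofuran-1(3H)-one
Product: 10 (S)-5-methoxy-6-methyl-3,7-bis(triphenylsilyloxy)isobenzofuran-1(3H)-one, via mono-silyl acetal 9 (not isolated)
Conditions: benzotetramisole [BTM, 20 mol%, antipode chosen for the (S)-silyl acetal], Ph3SiCl (2.6 equiv), iPr2NEt (3 equiv), 4 Å MS, THF, −40 °C → rt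
Reagents that add atoms: chlorotriphenylsilane, Cl[Si](c1ccccc1)(c1ccccc1)c1ccccc1
Why: Proposed new method: a silylative dynamic kinetic resolution of a hemiacetal, in which iPr2NEt keeps the two lactol enantiomers interconverting through the achiral open-chain 2-formylbenzoate while the chiral N-silyl isothiouronium formed from BTM and Ph3SiCl silylates one enantiomer faster (cation–π stacking over the benzo-lactone face versus the ring oxygen on the other side), giving the configurationally locked (S)-silyl acetal, any silyl ester of the open form being a reversible silyl donor back to the catalyst, and excess reagent then silylating the phenol on warming; the closest known reactions are the isothiourea/Ph3SiCl silylation-based kinetic resolution of cyclic benzylic alcohols and α-hydroxy lactones and the Lewis-base-catalysed acylative dynamic kinetic resolution of 3-hydroxyphthalides.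

Step 6
Reactants: 10 (S)-5-methoxy-6-methyl-3,7-bis(triphenylsilyloxy)isobenzofuran-1(3H)-one
Product: 11 (S)-6-(bromomethyl)-5-methoxy-3,7-bis(triphenylsilyloxy)isobenzofuran-1(3H)-one
Conditions: NBS (1.05 equiv), AIBN (cat.), PhCF3, 80 °C; used crude
Reagents that add atoms: N-bromosuccinimide, O=C1CCC(=O)N1Br
Why: Wohl–Ziegler benzylic bromination of the only aryl methyl group; the acetal C–H is shielded by Ph3Si and polarity-mismatched for Br•, non-polar radical conditions disfavour ring bromination, and no bond at the stereocentre is touched.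

Step 7
Reactants: 11 (S)-6-(bromomethyl)-5-methoxy-3,7-bis(triphenylsilyloxy)isobenzofuran-1(3H)-one; 3 rhizonic acid
Product: 12 [(3S)-5-methoxy-1-oxo-3,7-bis(triphenylsilyloxy)-1,3-dihydroisobenzofuran-6-yl]methyl 2-hydroxy-4-methoxy-3,6-dimethylbenzoate
Conditions: KHCO3, acetone, rt, dark
Reagents that add atoms: none
Why: SN2 O-alkylation of a carboxylate by an activated benzylic bromide; KHCO3 ionises only the CO2H of 3 (its chelated phenol stays protonated) and is too weak to open or desilylate the acetal.

Step 8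
Reactants: 12 [(3S)-5-methoxy-1-oxo-3,7-bis(triphenylsilyloxy)-1,3-dihydroisobenzofuran-6-yl]methyl 2-hydroxy-4-methoxy-3,6-dimethylbenzoate
Product: 13 [(3R)-3,7-dihydroxy-5-methoxy-1-oxo-1,3-dihydroisobenzofuran-6-yl]methyl 2-hydroxy-4-methoxy-3,6-dimethylbenzoate (target)
Conditions: 48% aq. HF, MeCN/THF, 0 °C; cold, base-free work-up
Reagents that add atoms: none
Why: Acidic fluoride desilylation attacks silicon only, so the C3–O bonds are never broken (retention), both silyl groups leave in one operation, and the base-free medium keeps the lactol closed while the benzylic ester and lactone survive.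

**Compound list**
1 | atraric acid (methyl 2,4-dihydroxy-3,6-dimethylbenzoate) | COC(=O)c1c(C)cc(O)c(C)c1O | starting material
2 | methyl rhizonate (methyl 2-hydroxy-4-methoxy-3,6-dimethylbenzoate) | COC(=O)c1c(C)cc(OC)c(C)c1O | intermediate
3 | rhizonic acid (2-hydroxy-4-methoxy-3,6-dimethylbenzoic acid) | Cc1cc(OC)c(C)c(O)c1C(=O)O | intermediate
4 | 2,4-dimethoxy-3-methylbenzoic acid | COc1ccc(C(=O)O)c(OC)c1C | starting material
5 | lithium 6-lithio-2,4-dimethoxy-3-methylbenzoate (dilithio benzoate, not isolated) | COc1cc([Li])c(C(=O)O[Li])c(OC)c1C | intermediate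
6 | 6-formyl-2,4-dimethoxy-3-methylbenzoic acid (formyl acid, open-chain tautomer, not isolated) | COc1cc(C=O)c(C(=O)O)c(OC)c1C | intermediate
7 | rac-3-hydroxy-5,7-dimethoxy-6-methylisobenzofuran-1(3H)-one | COc1cc2c(c(OC)c1C)C(=O)OC2O | intermediate
8 | rac-3,7-dihydroxy-5-methoxy-6-methylisobenzofuran-1(3H)-one | COc1cc2c(c(O)c1C)C(=O)OC2O | intermediate
9 | (S)-7-hydroxy-5-methoxy-6-methyl-3-(triphenylsilyloxy)isobenzofuran-1(3H)-one (mono-silyl acetal, not isolated) | COc1cc2c(c(O)c1C)C(=O)O[C@H]2O[Si](c1ccccc1)(c1ccccc1)c1ccccc1 | intermediate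
10 | (S)-5-methoxy-6-methyl-3,7-bis(triphenylsilyloxy)isobenzofuran-1(3H)-one | COc1cc2c(c(O[Si](c3ccccc3)(c3ccccc3)c3ccccc3)c1C)C(=O)O[C@H]2O[Si](c1ccccc1)(c1ccccc1)c1ccccc1 | intermediate
11 | (S)-6-(bromomethyl)-5-methoxy-3,7-bis(triphenylsilyloxy)isobenzofuran-1(3H)-one | COc1cc2c(c(O[Si](c3ccccc3)(c3ccccc3)c3ccccc3)c1CBr)C(=O)O[C@H]2O[Si](c1ccccc1)(c1ccccc1)c1ccccc1 | intermediate
12 | [(3S)-5-methoxy-1-oxo-3,7-bis(triphenylsilyloxy)-1,3-dihydroisobenzofuran-6-yl]methyl 2-hydroxy-4-methoxy-3,6-dimethylbenzoate | COc1cc(C)c(C(=O)OCc2c(OC)cc3c(c2O[Si](c4ccccc4)(c4ccccc4)c4ccccc4)C(=O)O[C@H]3O[Si](c2ccccc2)(c2ccccc2)c2ccccc2)c(O)c1C | intermediate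
13 | [(3R)-3,7-dihydroxy-5-methoxy-1-oxo-1,3-dihydroisobenzofuran-6-yl]methyl 2-hydroxy-4-methoxy-3,6-dimethylbenzoate (CNP0398000.1) | COc1cc(C)c(C(=O)OCc2c(OC)cc3c(c2O)C(=O)O[C@H]3O)c(O)c1C | target

**Step count and risks**
Total steps: 8. Longest linear sequence: 6 (steps 3–8, from 4 to 13); steps 1–2 form the convergent branch.

The three steps most likely to fail:

Step 5 (proposed new silylative dynamic kinetic resolution). Racemisation may lag behind silylation at low temperature, or the open-chain carboxylate may take up silicon and close without catalyst control. The fallback uses only known operations, sets out from 8 and comes back at 10. Compound 8 is silylated without a chiral catalyst (Ph3SiCl, imidazole, DMF, rt) to racemic 5-methoxy-6-methyl-3,7-bis(triphenylsilyloxy)isobenzofuran-1(3H)-one F1. Its enantiomers are separated by preparative SFC on an immobilised amylose tris(3,5-dimethylphenylcarbamate) phase (CO2/i-PrOH) to give 10. The unwanted (R)-5-methoxy-6-methyl-3,7-bis(triphenylsilyloxy)isobenzofuran-1(3H)-one F2 is desilylated with aq. HF in MeCN, which returns racemic 8 for another pass.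

Step 6 (benzylic bromination). The silyloxy/methoxy-substituted ring may brominate at C4 instead of at the methyl group. The fallback sets out from 9 (isolated when step 5 is run with 1.2 equiv of Ph3SiCl at −40 °C) and comes back at 13. Acetylation (Ac2O, pyridine, DMAP) gives (S)-7-acetoxy-5-methoxy-6-methyl-3-(triphenylsilyloxy)isobenzofuran-1(3H)-one F3, whose acetoxy group deactivates the ring. NBS/AIBN then gives (S)-7-acetoxy-6-(bromomethyl)-5-methoxy-3-(triphenylsilyloxy)isobenzofuran-1(3H)-one F4. Alkylation of 3 (KHCO3, acetone) gives [(3S)-7-acetoxy-5-methoxy-1-oxo-3-(triphenylsilyloxy)-1,3-dihydroisobenzofuran-6-yl]methyl 2-hydroxy-4-methoxy-3,6-dimethylbenzoate F5. NH4OAc in aqueous MeOH removes the aryl acetate to give [(3S)-7-hydroxy-5-methoxy-1-oxo-3-(triphenylsilyloxy)-1,3-dihydroisobenzofuran-6-yl]methyl 2-hydroxy-4-methoxy-3,6-dimethylbenzoate F6. Aq. HF in MeCN at 0 °C then gives 13.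

Step 7 (carboxylate alkylation). The electron-rich benzylic bromide may decompose, or the carboxylate/bicarbonate may strip silicon from the acetal. The fallback is base-free, sets out from 11 and comes back at 12. Compound 11 is solvolysed (CaCO3, acetone/H2O, 40 °C) to (S)-6-(hydroxymethyl)-5-methoxy-3,7-bis(triphenylsilyloxy)isobenzofuran-1(3H)-one F7. This alcohol is esterified with 3 under Mitsunobu conditions (PPh3, DIAD, THF, 0 °C) to give 12.

**Further compounds**
F1 | step 5 | rac-5-methoxy-6-methyl-3,7-bis(triphenylsilyloxy)isobenzofuran-1(3H)-one | COc1cc2c(c(O[Si](c3ccccc3)(c3ccccc3)c3ccccc3)c1C)C(=O)OC2O[Si](c1ccccc1)(c1ccccc1)c1ccccc1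
F2 | step 5 | (R)-5-methoxy-6-methyl-3,7-bis(triphenylsilyloxy)isobenzofuran-1(3H)-one | COc1cc2c(c(O[Si](c3ccccc3)(c3ccccc3)c3ccccc3)c1C)C(=O)O[C@@H]2O[Si](c1ccccc1)(c1ccccc1)c1ccccc1
F3 | step 6 | (S)-7-acetoxy-5-methoxy-6-methyl-3-(triphenylsilyloxy)isobenzofuran-1(3H)-one | COc1cc2c(c(OC(C)=O)c1C)C(=O)O[C@H]2O[Si](c1ccccc1)(c1ccccc1)c1ccccc1
F4 | step 6 | (S)-7-acetoxy-6-(bromomethyl)-5-methoxy-3-(triphenylsilyloxy)isobenzofuran-1(3H)-one | COc1cc2c(c(OC(C)=O)c1CBr)C(=O)O[C@H]2O[Si](c1ccccc1)(c1ccccc1)c1ccccc1
F5 | step 6 | [(3S)-7-acetoxy-5-methoxy-1-oxo-3-(triphenylsilyloxy)-1,3-dihydroisobenzofuran-6-yl]methyl 2-hydroxy-4-methoxy-3,6-dimethylbenzoate | COc1cc(C)c(C(=O)OCc2c(OC)cc3c(c2OC(C)=O)C(=O)O[C@H]3O[Si](c2ccccc2)(c2ccccc2)c2ccccc2)c(O)c1C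
F6 | step 6 | [(3S)-7-hydroxy-5-methoxy-1-oxo-3-(triphenylsilyloxy)-1,3-dihydroisobenzofuran-6-yl]methyl 2-hydroxy-4-methoxy-3,6-dimethylbenzoate | COc1cc(C)c(C(=O)OCc2c(OC)cc3c(c2O)C(=O)O[C@H]3O[Si](c2ccccc2)(c2ccccc2)c2ccccc2)c(O)c1C
F7 | step 7 | (S)-6-(hydroxymethyl)-5-methoxy-3,7-bis(triphenylsilyloxy)isobenzofuran-1(3H)-one | COc1cc2c(c(O[Si](c3ccccc3)(c3ccccc3)c3ccccc3)c1CO)C(=O)O[C@H]2O[Si](c1ccccc1)(c1ccccc1)c1ccccc1
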